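Remark: the target has no stereogenic element. Ring A is the 2,4-dihydroxy-6-propylbenzoyl ring and ring B the methyl 2-methoxy-6-propylbenzoate ring. Polyketo compounds are written as keto tautomers although they are largely enolised.

## The problem

Target 13 is a depside. The carboxyl carbon of ring A (C1 carboxyl, C2–OH, C4–OH, C6–propyl) is esterified to the C4 oxygen of ring B (C1–CO2Me, C2–OMe, C6–propyl). With no stereocentre, the difficulty lies in connectivity and in telling oxygen atoms apart.

The ester carbonyl of ring A sits between an ortho hydroxyl and an ortho propyl group. Its partner is a phenol deactivated by a para ester. The classical acylation therefore joins a hindered acid to a poor nucleophile and needs both ring A hydroxyls masked.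

Both rings carry the same 1-carboxyl-2,4-dioxy-6-propyl pattern, yet their four phenolic oxygens must end in three states: two free (ring A), one methyl ether (ring B, C2) and one acylated (ring B, C4). In ring B the chelated C2 oxygen is the less reactive one but is the one to be methylated.

The aryl ester is cleaved or transesterified by hydroxide and alkoxide. The depside bond should therefore be made last, without nucleophilic base, and nothing should have to be removed from ring A afterwards.

The feature that opens a way is the oxygen pattern of ring A. The ester carbon, C2 and C4 bear oxygen and C6 bears the propyl chain, so the ester carbon, the six ring carbons and the propyl group are a folded 3,5,7-trioxodecanoyl chain. The ring bond C1–C6 is its aldol bond and the ester carbon is the chain terminus. Ring B has the same origin, so one open-chain precursor can serve both rings.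

## Retrosynthesis

**Ring A opened (13 to 12).** Ring A is cut at the C1–C6 bond, between the carboxyl-bearing and the propyl-bearing carbon, with formal addition of water. This gives the aryl 3,5,7-trioxodecanoate 12. Cutting the ester C–O bond first would keep a finished, hindered ring A and force protection of its two hydroxyls. The aldol cut removes ring A, its free phenols and the steric problem together. The forward reaction asks that chain C2 add to the C7 ketone rather than C6 to the ester carbonyl, and that water leave under conditions an aryl ester survives.

**Depside bond (12 to 11 + 10, then 5).** The ester C(=O)–O bond of 12 is cut to acylketene 11 and phenol 10. Ketene 11 is the retro-cycloaddition product of diketo-dioxinone 5, by loss of acetone. A conventional activated triketo acid would self-condense; the dioxinone stores the ketene in a neutral form that heat alone releases. The acyl carbon is an unhindered sp carbon when the C–O bond forms, because neither ortho substituent exists yet. Compound 5 has no arene and 10 is a single ring. The forward reaction asks that the O–H of 10 capture the ketene faster than the ketene cyclises onto its own enol oxygen.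

**Ring B from the same chain (10 to 9, 8, 7, 6, then 5).** Phenol 10 comes from benzyl ether 9. Cutting the methyl ether and methyl ester C–O bonds of 9 leads through phenoxide 8 to benzodioxinone 7, and debenzylation gives 6. Ring B of 6 is cut at the same aldol bond (C4a–C5) and returns to 5. Aromatising 5 with the dioxinone intact ties the carboxyl and the ortho oxygen into one acetonide and leaves only the para oxygen free. The ring construction itself differentiates the two oxygens of ring B, in the sense needed. A ring B with both hydroxyls free would alkylate first at the wrong, non-chelated oxygen. The forward steps ask only for benzylation of the one free phenol, methoxide opening that delivers CO2Me and releases exactly the oxygen to be methylated, and hydrogenolysis.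

**The chain (5 to 3 + 4, then 1 + 2).** The bond between the terminal CH2 and the butanoyl carbonyl of 5 is cut to keto-dioxinone 3 and Weinreb amide 4. Compound 3 is cut at the corresponding acetyl bond to dioxinone 1 and acetyl chloride 2. The order acetyl first, butanoyl second is required, because the dianion of 3 reacts at its terminal methyl and so extends the chain linearly. All three building blocks are commercial.

## Roads not taken

Alternative 1: the most obvious cut is the depside C(=O)–O bond with both rings finished. The forward step is condensation of 2,4-bis(benzyloxy)-6-propylbenzoic acid A1 with phenol 10 (carbodiimide or trifluoroacetic anhydride) to the bis-benzyl depside A2, then hydrogenolysis. A1 needs its own multi-step synthesis with two protecting groups put on and taken off. Its carbonyl, flanked by two ortho substituents, must acylate a deactivated phenol. Ring B must still be made separately. The chosen plan forms the same bond before ring A exists and draws both rings from one precursor.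

Alternative 2: the same bond is cut, but the acyl donor is benzodioxinone 6. Irradiation would expel acetone to give quinone ketene A3, to be captured by 10 to give 13 directly. The free 7-OH of 6 and of A3 is itself a phenol and would compete with 10, so a protecting group and a deprotection return. Both 10 and the product are aryl benzoates that absorb in the same region, so photo-Fries rearrangement of the depside threatens the product. The thermal ketene route needs no light and no protection of ring A.

Alternative 3: a true dimerisation, in which ketene 11 is captured by the free phenol of 6 to give depside acetonide A4, with ring B finished afterwards. Converting A4 into 13 would need alkoxide opening of the acetonide in the presence of the equally labile depside ester. It would then need methylation of the chelated ring B hydroxyl in the presence of the two more reactive ring A hydroxyls. Neither selection has a structural basis. The chosen plan makes all adjustments to ring B before the depside bond and ring A exist.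

Key step: step 7

## Route

Step 1
Reactants: 1 2,2,6-trimethyl-4H-1,3-dioxin-4-one; 2 acetyl chloride
Product: 3 2,2-dimethyl-6-(2-oxopropyl)-4H-1,3-dioxin-4-one
Conditions: 1 and LiN(SiMe3)2 (2 equiv each per 2), THF, −78 °C; then 2; aq. NH4Cl
Reagents that add atoms: none
Why: Deprotonation of the C6 methyl of 1 gives the lithium dienolate, which is C-acylated at its γ-carbon by 2 (vinylogous Claisen-type acylation); two equivalents of dienolate are used because 3 is more acidic than 1 and is deprotonated as it forms.

Step 2
Reactants: 3 2,2-dimethyl-6-(2-oxopropyl)-4H-1,3-dioxin-4-one; 4 N-methoxy-N-methylbutanamide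
Product: 5 6-(2,4-dioxoheptyl)-2,2-dimethyl-4H-1,3-dioxin-4-one
Conditions: LiN(iPr)2 (2.2 equiv), THF, −78 °C; 4, −78 → −40 °C; aq. NH4Cl
Reagents that add atoms: none
Why: Double deprotonation of 3 (first the doubly activated CH2, then the terminal CH3) gives a dianion whose more basic terminal carbanion attacks Weinreb amide 4 (β-dicarbonyl dianion acylation); the chelated tetrahedral adduct releases the 1,3-diketone only on quench, which prevents over-acylation.

Step 3
Reactants: 5 6-(2,4-dioxoheptyl)-2,2-dimethyl-4H-1,3-dioxin-4-one
Product: 6 7-hydroxy-2,2-dimethyl-5-propyl-4H-1,3-benzodioxin-4-one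
Conditions: Et3N, CH2Cl2, rt
Reagents that add atoms: none
Why: Et3N forms the dienolate of 5, whose dioxinone C5 adds to the propyl ketone in a 6-exo-trig aldol, and loss of water with enolisation gives the arene (base-mediated aromatisation of diketo-dioxinones to resorcylate acetonides); the carboxyl and ortho oxygen stay tied in the acetonide, so only the para hydroxyl is free.

Step 4
Reactants: 6 7-hydroxy-2,2-dimethyl-5-propyl-4H-1,3-benzodioxin-4-one
Product: 7 7-(benzyloxy)-2,2-dimethyl-5-propyl-4H-1,3-benzodioxin-4-one
Conditions: BnBr, K2CO3, acetone, reflux
Reagents that add atoms: benzyl bromide, BrCc1ccccc1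
Why: Williamson etherification of the only free phenol; the acetonide ester is inert to carbonate in an aprotic solvent.

Step 5
Reactants: 7 7-(benzyloxy)-2,2-dimethyl-5-propyl-4H-1,3-benzodioxin-4-one
Product: 9 methyl 4-(benzyloxy)-2-methoxy-6-propylbenzoate, via sodium phenoxide 8 (not isolated)
Conditions: NaOMe (1.2 equiv), MeOH–THF, 0 °C → rt; evaporate; MeI, DMF, rt → 40 °C
Reagents that add atoms: sodium methoxide, [Na+].[O-]C; iodomethane, CI
Why: Methoxide adds to the activated acetonide ester carbonyl and the hemiketal alkoxide collapses with loss of acetone to phenoxide 8 (alkoxide opening of salicylate acetonides); the oxygen released is by construction the one ortho to the new methyl ester, and its sodium salt is O-methylated by MeI in DMF (Williamson).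

Step 6
Reactants: 9 methyl 4-(benzyloxy)-2-methoxy-6-propylbenzoate
Product: 10 methyl 4-hydroxy-2-methoxy-6-propylbenzoate
Conditions: H2 (1 atm), 10% Pd/C, EtOAc, rt
Reagents that add atoms: none
Why: Hydrogenolysis of the benzyl ether; no other reducible group is present.

Step 7
Reactants: 5 6-(2,4-dioxoheptyl)-2,2-dimethyl-4H-1,3-dioxin-4-one; 10 methyl 4-hydroxy-2-methoxy-6-propylbenzoate
Product: 13 3-methoxy-4-(methoxycarbonyl)-5-propylphenyl 2,4-dihydroxy-6-propylbenzoate, via acylketene 11 (not isolated), via triketo aryl ester 12 (not isolated)
Conditions: 10 (1.5 equiv), PhMe, 110 °C, N2 sweep; then rt, Et3N; 1 M HCl wash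
Reagents that add atoms: none
Why: Heating 5 causes a retro-hetero-Diels–Alder loss of acetone to acylketene 11, and the O–H of 10 adds to the ketene through a six-centre transition state to give β-keto aryl ester 12, so the depside C(=O)–O bond forms at an unhindered sp carbon before either ortho substituent of ring A exists. Et3N then forms the C2 enolate of 12, which adds to the C7 propyl ketone in a 6-(enolendo)-exo-trig aldol, the only ring closure of the step. β-Elimination of water and enolisation of the two remaining ring carbonyls give ring A with its 2- and 4-hydroxyls free, and no stereocentre is formed. The closest known reaction type is the dioxinone thermolysis, ketene capture and aromatisation cascade that gives resorcylate esters from alcohols, together with the acetoacetylation of phenols by dioxinones. The first selectivity needed is intermolecular capture by 10 over intramolecular O-acylation of 11 (pyranone formation); excess 10 at high concentration and the acidity of this para-ester phenol favour the concerted addition. The second is aldol at the ketone over Claisen attack of C6 on the aryl ester or E1cB loss of aryloxide; the ketone is the more electrophilic carbonyl, aldol followed by aromatisation is irreversible, and any ketene released is recaptured by the excess 10 still present. The regiochemistry of ring A is fixed by chain length, since C2 to C7 is the only six-membered aldol available.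

## Compound list

1 | 2,2,6-trimethyl-4H-1,3-dioxin-4-one | CC1=CC(=O)OC(C)(C)O1 | starting material
2 | acetyl chloride | CC(=O)Cl | starting material
3 | 2,2-dimethyl-6-(2-oxopropyl)-4H-1,3-dioxin-4-one | CC(=O)CC1=CC(=O)OC(C)(C)O1 | intermediate
4 | N-methoxy-N-methylbutanamide | CCCC(=O)N(C)OC | starting material
5 | 6-(2,4-dioxoheptyl)-2,2-dimethyl-4H-1,3-dioxin-4-one | CCCC(=O)CC(=O)CC1=CC(=O)OC(C)(C)O1 | intermediate
6 | 7-hydroxy-2,2-dimethyl-5-propyl-4H-1,3-benzodioxin-4-one | CCCc1cc(O)cc2OC(C)(C)OC(=O)c12 | intermediate
7 | 7-(benzyloxy)-2,2-dimethyl-5-propyl-4H-1,3-benzodioxin-4-one | CCCc1cc(OCc3ccccc3)cc2OC(C)(C)OC(=O)c12 | intermediate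
8 | sodium 5-(benzyloxy)-2-(methoxycarbonyl)-3-propylphenolate | CCCc1cc(OCc2ccccc2)cc([O-])c1C(=O)OC.[Na+] | intermediate
9 | methyl 4-(benzyloxy)-2-methoxy-6-propylbenzoate | CCCc1cc(OCc2ccccc2)cc(OC)c1C(=O)OC | intermediate
10 | methyl 4-hydroxy-2-methoxy-6-propylbenzoate | CCCc1cc(O)cc(OC)c1C(=O)OC | intermediate
11 | dec-1-ene-1,3,5,7-tetrone (acylketene) | CCCC(=O)CC(=O)CC(=O)C=C=O | intermediate
12 | 3-methoxy-4-(methoxycarbonyl)-5-propylphenyl 3,5,7-trioxodecanoate | CCCC(=O)CC(=O)CC(=O)CC(=O)Oc1cc(CCC)c(C(=O)OC)c(OC)c1 | intermediate
13 | 3-methoxy-4-(methoxycarbonyl)-5-propylphenyl 2,4-dihydroxy-6-propylbenzoate | CCCc1cc(O)cc(O)c1C(=O)Oc1cc(CCC)c(C(=O)OC)c(OC)c1 | target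

## Step count and risks

Total step count: 7. Longest linear sequence: 7 steps (1 → 3 → 5 → 6 → 7 → 9 → 10 → 13). Compound 5 is the branch point and enters again in step 7.

**Step 7 (key step).** Capture of the ketene by the phenol may lose to cyclisation of the ketene onto its own enol oxygen, because a para-ester phenol is a weaker nucleophile than an aliphatic alcohol. During the amine treatment, ring closure at the aryl ester carbonyl or E1cB expulsion of the aryloxide may compete with the aldol, because the aryloxide is a good leaving group. The fallback sets out from 7 and returns at 13. Hydrolysis of 7 (KOH, DMSO–H2O) would give 4-(benzyloxy)-2-hydroxy-6-propylbenzoic acid F1. Condensation of F1 with 10 by trifluoroacetic anhydride in toluene, a classical depside coupling in which the chelated ortho hydroxyl does not interfere, would give 3-methoxy-4-(methoxycarbonyl)-5-propylphenyl 4-(benzyloxy)-2-hydroxy-6-propylbenzoate F2. Hydrogenolysis (H2, Pd/C) would give 13.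

**Step 2.** Proton exchange between the terminal carbanion and more acidic sites may give incomplete or misdirected acylation, and 5 may aromatise prematurely during work-up or chromatography. The fallback sets out from 1 and returns at 5, moving the acylation to a doubly activated carbon. The dienolate of 1 would be acylated with allyl 3-chloro-3-oxopropanoate to give allyl 4-(2,2-dimethyl-4-oxo-4H-1,3-dioxin-6-yl)-3-oxobutanoate F3. Soft enolisation and C-acylation with butanoyl chloride (MgCl2, pyridine, CH2Cl2) would give allyl 2-[2-(2,2-dimethyl-4-oxo-4H-1,3-dioxin-6-yl)acetyl]-3-oxohexanoate F4, an enolised tricarbonyl with no defined configuration. Deallylation and decarboxylation with Pd(PPh3)4 (zerovalent palladium) and morpholine would give 5.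

**Step 1.** Proton transfer from the product consumes dienolate, and O-acylation or double acylation of the dienolate may lower conversion. The fallback sets out from 1 and returns at 3, replacing acylation by aldol addition and oxidation. Silylation of the dienolate (LiN(iPr)2, Me3SiCl) would give [(2,2-dimethyl-6-methylidene-6H-1,3-dioxin-4-yl)oxy]trimethylsilane F5. A vinylogous Mukaiyama aldol with acetaldehyde (BF3·OEt2, CH2Cl2, −78 °C) would give racemic 6-(2-hydroxypropyl)-2,2-dimethyl-4H-1,3-dioxin-4-one F6. Dess–Martin oxidation would give 3.

**Step 5.** In the telescoped mode, methylation of the hindered, chelated phenoxide may stay incomplete, and adventitious hydroxide may hydrolyse the ester. The fallback sets out from 5 and returns at 9, differentiating the oxygens by chelation instead of by the acetonide. Thermolysis of 5 with methanol in toluene, then Cs2CO3 in MeOH and acidification, would give methyl 2,4-dihydroxy-6-propylbenzoate F7. Selective benzylation of the non-chelated para hydroxyl (BnBr, 1 equiv, K2CO3, acetone) would give methyl 4-(benzyloxy)-2-hydroxy-6-propylbenzoate F8. Methylation with dimethyl sulfate and K2CO3 in refluxing acetone would give 9.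

## Further compounds

F1 | step 7 | 4-(benzyloxy)-2-hydroxy-6-propylbenzoic acid | CCCc1cc(OCc2ccccc2)cc(O)c1C(=O)O
F2 | step 7 | 3-methoxy-4-(methoxycarbonyl)-5-propylphenyl 4-(benzyloxy)-2-hydroxy-6-propylbenzoate | CCCc1cc(OCc2ccccc2)cc(O)c1C(=O)Oc1cc(CCC)c(C(=O)OC)c(OC)c1
F3 | step 2 | allyl 4-(2,2-dimethyl-4-oxo-4H-1,3-dioxin-6-yl)-3-oxobutanoate | C=CCOC(=O)CC(=O)CC1=CC(=O)OC(C)(C)O1
F4 | step 2 | allyl 2-[2-(2,2-dimethyl-4-oxo-4H-1,3-dioxin-6-yl)acetyl]-3-oxohexanoate | CCCC(=O)C(C(=O)OCC=C)C(=O)CC1=CC(=O)OC(C)(C)O1
F5 | step 1 | [(2,2-dimethyl-6-methylidene-6H-1,3-dioxin-4-yl)oxy]trimethylsilane | C=C1C=C(O[Si](C)(C)C)OC(C)(C)O1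
F6 | step 1 | 6-(2-hydroxypropyl)-2,2-dimethyl-4H-1,3-dioxin-4-one (racemic) | CC(O)CC1=CC(=O)OC(C)(C)O1
F7 | step 5 | methyl 2,4-dihydroxy-6-propylbenzoate | CCCc1cc(O)cc(O)c1C(=O)OC
F8 | step 5 | methyl 4-(benzyloxy)-2-hydroxy-6-propylbenzoate | CCCc1cc(OCc2ccccc2)cc(O)c1C(=O)OC
A1 | alternative 1 | 2,4-bis(benzyloxy)-6-propylbenzoic acid | CCCc1cc(OCc2ccccc2)cc(OCc2ccccc2)c1C(=O)O
A2 | alternative 1 | 3-methoxy-4-(methoxycarbonyl)-5-propylphenyl 2,4-bis(benzyloxy)-6-propylbenzoate | CCCc1cc(OCc2ccccc2)cc(OCc2ccccc2)c1C(=O)Oc1cc(CCC)c(C(=O)OC)c(OC)c1
A3 | alternative 2 | 3-hydroxy-6-(oxomethylidene)-5-propylcyclohexa-2,4-dien-1-one | CCCC1=CC(O)=CC(=O)C1=C=O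
A4 | alternative 3 | 2,2-dimethyl-4-oxo-5-propyl-4H-1,3-benzodioxin-7-yl 2,4-dihydroxy-6-propylbenzoate | CCCc1cc(O)cc(O)c1C(=O)Oc1cc(CCC)c2C(=O)OC(C)(C)Oc2c1
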